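**Plan**

- Prostanoid locants are used: ester carbon C1, acetoxy carbinol C4, ring C8–C12 with the C9 ketone and the quaternary acetoxy carbon C12, ω-chain C13–C20.
- Enabling feature: in ring C8–C12 the C9 carbonyl is bonded to C8 of the exocyclic C7=C8 alkene, and the C7 hydrogen lies cis to C9. This is what syn addition of an aldehyde C9–H across a C7≡C8 alkyne leaves behind. The retrosynthesis therefore first removes the C10=C11 double bond (ketone dehydrogenation) and then cuts the ring bond C8–C9, giving an acyclic 5-alkynal.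
- The alkynal is cut at C6–C7 (Sonogashira) into a C1–C6 (Z)-iodoalkene and a C7–C20 tertiary propargylic alcohol. The latter is cut at C7≡C8 (alkyne from an aldehyde), C15–C16 (alkyne/propargyl bromide coupling), C13–C14 (acetylide opening of an epoxide) and C11–C12 (B-alkyl Suzuki coupling).
- Forward: the side chain (steps 1–5) and the open-chain core (steps 6–12) are made separately and joined in step 13. The only ring, C8–C12, closes in step 17, and the enone is installed last (steps 18–19).
- Stereochemistry: C12 from Sharpless epoxidation of a 2-substituted allylic alcohol with L-(+)-DIPT; C4 from asymmetric transfer hydrogenation of an ynone with the (R,R)-TsDPEN–Ru catalyst; 5Z from diimide reduction of an iodoalkyne; 14Z and 17Z from Lindlar reduction; 7E from the syn hydroacylation.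

Key step: step 17

Remark: the CIP descriptor of the quaternary carbinol carbon changes along the route (S in 12, R in 13–23, S in 24 and 25). This comes only from priority changes of its neighbours; the spatial arrangement set in step 7 is never touched again.

**Route**

Step 1
Reactants: 1 methyl 4-chloro-4-oxobutanoate; 2 ethynyltrimethylsilane
Product: 3 methyl 4-oxo-6-(trimethylsilyl)hex-5-ynoate
Conditions: PdCl2(PPh3)2 (2 mol %), CuI (4 mol %), Et3N (1.2 equiv), THF, rt
Reagents that add atoms: none
Why: Acyl Sonogashira coupling of an acid chloride with a terminal alkyne gives the silyl ynone directly, the methyl ester being inert and the silyl group blocking the alkyne terminus.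

Step 2
Reactants: 3 methyl 4-oxo-6-(trimethylsilyl)hex-5-ynoate
Product: 4 methyl (4R)-4-hydroxy-6-(trimethylsilyl)hex-5-ynoate
Conditions: Ru[(R,R)-TsDPEN](p-cymene) (0.5 mol %), i-PrOH, rt; crude product taken on at once
Reagents that add atoms: none
Why: In this Noyori asymmetric transfer hydrogenation of an alkynyl ketone the alkyne takes the place usually held by an aryl group in the six-membered hydride-transfer transition state, so the (R,R) catalyst should give the (R)-propargylic alcohol (C4), and the base-free medium limits lactonisation of the γ-hydroxy ester.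

Step 3
Reactants: 4 methyl (4R)-4-hydroxy-6-(trimethylsilyl)hex-5-ynoate
Product: 5 methyl (4R)-4-acetoxy-6-(trimethylsilyl)hex-5-ynoate
Conditions: Ac2O, pyridine, DMAP (cat.), CH2Cl2, 0 °C → rt
Reagents that add atoms: acetic anhydride, CC(=O)OC(C)=O
Why: DMAP-catalysed acetylation of the secondary alcohol installs the C4 acetate of the target and removes the risk of γ-lactone formation.

Step 4
Reactants: 5 methyl (4R)-4-acetoxy-6-(trimethylsilyl)hex-5-ynoate
Product: 6 methyl (4R)-4-acetoxy-6-iodohex-5-ynoate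
Conditions: NIS (1.2 equiv), AgNO3 (10 mol %), DMF, rt, dark
Reagents that add atoms: N-iodosuccinimide, O=C1CCC(=O)N1I
Why: Silver-catalysed iododesilylation of a trimethylsilylalkyne (through the silver acetylide) gives the 1-iodoalkyne without touching the esters.

Step 5
Reactants: 6 methyl (4R)-4-acetoxy-6-iodohex-5-ynoate
Product: 7 methyl (4R,5Z)-4-acetoxy-6-iodohex-5-enoate
Conditions: 2-nitrobenzenesulfonyl hydrazide (2.5 equiv), Et3N, THF/i-PrOH 1:1, rt
Reagents that add atoms: none
Why: Diimide generated in the flask adds H2 in a concerted syn manner to the iodoalkyne, which should give only the (Z)-iodoalkene and leave the C–I bond, the acetate and the ester alone.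

Step 6
Reactants: 8 tert-butyldimethyl(prop-2-en-1-yloxy)silane; 9 2-bromoprop-2-en-1-ol
Product: 11 2-{3-[(tert-butyldimethylsilyl)oxy]propyl}prop-2-en-1-ol, via alkyl-9-BBN borane 10 (not isolated)
Conditions: 9-BBN (0.5 M in THF), 0 °C → rt; then 9, Pd(dppf)Cl2 (3 mol %), aq K3PO4 (3 M), DMF, rt
Reagents that add atoms: 9-borabicyclo[3.3.1]nonane (9-BBN), B1C2CCCC1CCC2 (its boron and carbons stay only in intermediate 10; product 11 keeps one hydrogen from it)
Why: Anti-Markovnikov hydroboration of the allyl ether followed by B-alkyl Suzuki–Miyaura coupling with the 1,1-disubstituted vinyl bromide forms C11–C12 and gives the 2-substituted allylic alcohol in one flask.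

Step 7
Reactants: 11 2-{3-[(tert-butyldimethylsilyl)oxy]propyl}prop-2-en-1-ol
Product: 12 [(2S)-2-{3-[(tert-butyldimethylsilyl)oxy]propyl}oxiran-2-yl]methanol
Conditions: Ti(Oi-Pr)4 (10 mol %), L-(+)-DIPT (12 mol %), t-BuOOH (2 equiv), 4 Å MS, CH2Cl2, −20 °C
Reagents that add atoms: tert-butyl hydroperoxide, CC(C)(C)OO
Why: In this Sharpless asymmetric epoxidation the L-(+)-tartrate ligand should deliver the peroxide oxygen to the alkene face that makes the new quaternary carbon (S), as it does in the conversion of 2-methylallyl alcohol into (S)-2-methylglycidol, and this fixes C12 of the target.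

Step 8
Reactants: 12 [(2S)-2-{3-[(tert-butyldimethylsilyl)oxy]propyl}oxiran-2-yl]methanol
Product: 13 (2R)-2-{3-[(tert-butyldimethylsilyl)oxy]propyl}pent-4-yne-1,2-diol
Conditions: LiC≡CH·H2NCH2CH2NH2 (4 equiv), DMSO, 0 °C → rt; then H2O
Reagents that add atoms: lithium acetylide–ethylenediamine complex, [Li+].[C-]#C.NCCN
Why: SN2 opening of the 2,2-disubstituted epoxide by acetylide at its CH2 terminus forms C13–C14 without touching the quaternary centre, and a Payne rearrangement of the alkoxide is degenerate here (it regenerates the same enantiomer), so the free hydroxyl needs no protection.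

Step 9
Reactants: 13 (2R)-2-{3-[(tert-butyldimethylsilyl)oxy]propyl}pent-4-yne-1,2-diol; 14 1-bromopent-2-yne
Product: 15 (2R)-2-{3-[(tert-butyldimethylsilyl)oxy]propyl}deca-4,7-diyne-1,2-diol
Conditions: CuI (1.0 equiv), Cs2CO3 (1.5 equiv), DMF, rt
Reagents that add atoms: none
Why: Copper-mediated coupling of a terminal alkyne with a propargylic bromide (copper acetylide, SN2) forms C15–C16 and gives the skipped diyne, free hydroxyls being tolerated.

Step 10
Reactants: 15 (2R)-2-{3-[(tert-butyldimethylsilyl)oxy]propyl}deca-4,7-diyne-1,2-diol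
Product: 16 (2R,4Z,7Z)-2-{3-[(tert-butyldimethylsilyl)oxy]propyl}deca-4,7-diene-1,2-diol
Conditions: H2 (1 atm), Lindlar catalyst, quinoline, EtOAc, rt
Reagents that add atoms: none
Why: Lindlar semihydrogenation adds H2 syn to each alkyne of the skipped diyne and should give the 14Z,17Z diene, quinoline being there to stop over-reduction.

Step 11
Reactants: 16 (2R,4Z,7Z)-2-{3-[(tert-butyldimethylsilyl)oxy]propyl}deca-4,7-diene-1,2-diol
Product: 17 (2R,4Z,7Z)-2-{3-[(tert-butyldimethylsilyl)oxy]propyl}-2-hydroxydeca-4,7-dienal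
Conditions: SO3·pyridine, DMSO, i-Pr2NEt, CH2Cl2, 0 °C
Reagents that add atoms: none
Why: Parikh–Doering oxidation takes only the primary alcohol of the 1,2-diol to the aldehyde, since the tertiary alcohol cannot be oxidised, activated DMSO does not cleave glycols, and the aldehyde has no α-hydrogen to epimerise.

Step 12
Reactants: 17 (2R,4Z,7Z)-2-{3-[(tert-butyldimethylsilyl)oxy]propyl}-2-hydroxydeca-4,7-dienal
Product: 18 (4R,6Z,9Z)-1-[(tert-butyldimethylsilyl)oxy]-4-ethynyldodeca-6,9-dien-4-ol
Conditions: dimethyl (1-diazo-2-oxopropyl)phosphonate, K2CO3, MeOH, 0 °C → rt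
Reagents that add atoms: dimethyl (1-diazo-2-oxopropyl)phosphonate, CC(=O)C(=[N+]=[N-])P(=O)(OC)OC
Why: Seyferth–Gilbert homologation with the Ohira–Bestmann reagent (Horner–Wadsworth–Emmons-type addition, loss of N2, 1,2-hydride shift of the alkylidene carbene) turns the non-enolisable aldehyde into the terminal alkyne C7≡C8 under mild base that tolerates the free tertiary hydroxyl.

Step 13
Reactants: 18 (4R,6Z,9Z)-1-[(tert-butyldimethylsilyl)oxy]-4-ethynyldodeca-6,9-dien-4-ol; 7 methyl (4R,5Z)-4-acetoxy-6-iodohex-5-enoate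
Product: 19 methyl (4R,5Z,9R,11Z,14Z)-4-acetoxy-9-{3-[(tert-butyldimethylsilyl)oxy]propyl}-9-hydroxyheptadeca-5,11,14-trien-7-ynoate
Conditions: PdCl2(PPh3)2 (5 mol %), CuI (10 mol %), Et3N (3 equiv), degassed THF, 0 °C → rt
Reagents that add atoms: none
Why: Sonogashira coupling of the terminal alkyne with the (Z)-iodoalkene forms C6–C7 with retention of alkene geometry, oxidative addition into C–I being far faster than ionisation of the allylic acetate and the tertiary amine offering no nucleophile for a π-allyl.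

Step 14
Reactants: 19 methyl (4R,5Z,9R,11Z,14Z)-4-acetoxy-9-{3-[(tert-butyldimethylsilyl)oxy]propyl}-9-hydroxyheptadeca-5,11,14-trien-7-ynoate
Product: 20 methyl (4R,5Z,9R,11Z,14Z)-4,9-diacetoxy-9-{3-[(tert-butyldimethylsilyl)oxy]propyl}heptadeca-5,11,14-trien-7-ynoate
Conditions: Ac2O (5 equiv), DMAP (1 equiv), Et3N, CH2Cl2, rt
Reagents that add atoms: acetic anhydride, CC(=O)OC(C)=O
Why: DMAP-catalysed acetylation of the tertiary propargylic alcohol (little hindered on its alkyne side) gives the C12 acetate, placed after the coupling so that no propargylic ester meets Pd(0).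

Step 15
Reactants: 20 methyl (4R,5Z,9R,11Z,14Z)-4,9-diacetoxy-9-{3-[(tert-butyldimethylsilyl)oxy]propyl}heptadeca-5,11,14-trien-7-ynoate
Product: 21 methyl (4R,5Z,9R,11Z,14Z)-4,9-diacetoxy-9-(3-hydroxypropyl)heptadeca-5,11,14-trien-7-ynoate
Conditions: HF·pyridine, pyridine, THF, 0 °C → rt
Reagents that add atoms: none
Why: Buffered HF·pyridine cleaves the primary silyl ether, while the acetates, the methyl ester and the skipped diene are stable to it.

Step 16
Reactants: 21 methyl (4R,5Z,9R,11Z,14Z)-4,9-diacetoxy-9-(3-hydroxypropyl)heptadeca-5,11,14-trien-7-ynoate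
Product: 22 methyl (4R,5Z,9R,11Z,14Z)-4,9-diacetoxy-9-(3-oxopropyl)heptadeca-5,11,14-trien-7-ynoate (the C9 aldehyde in prostanoid numbering, 12R)
Conditions: Dess–Martin periodinane, pyridine, CH2Cl2, 0 °C → rt
Reagents that add atoms: none
Why: Dess–Martin oxidation of the primary alcohol gives the aldehyde under nearly neutral conditions, and the C12 acetate keeps it from closing to a lactol.

Step 17
Reactants: 22 methyl (4R,5Z,9R,11Z,14Z)-4,9-diacetoxy-9-(3-oxopropyl)heptadeca-5,11,14-trien-7-ynoate
Product: 23 methyl (4R,5Z,7E,12R,14Z,17Z)-4,12-diacetoxy-9-oxoprosta-5,7,14,17-tetraenoate (10,11-dihydro-17,18-dehydroclavulone I)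
Conditions: [Rh(cod)2]BF4 (10 mol %), rac-BINAP (10 mol %), CH2Cl2, H2 (1 atm, 30 min) then Ar; add 22, rt
Reagents that add atoms: none
Why: Cationic Rh(I) inserts into the C9 aldehyde C–H to give an acyl rhodium(III) hydride, the tethered C7≡C8 alkyne inserts syn into Rh–H (H to C7, Rh to C8) to give a six-membered acyl(alkenyl)rhodacycle, and C8–C9 reductive elimination releases the ketone and the catalyst. The closest known reaction is the cationic Rh(I)–bisphosphine cyclisation of 5-alkynals to (E)-2-alkylidenecyclopentanones at room temperature. The one ring, C8–C12, closes in 5-exo-dig mode. No stereocentre is created; the quaternary C12 is untouched, and the new C7=C8 geometry (7E, hydrogen cis to C9) follows from the syn hydrometalation and the retentive reductive elimination. The step needs exo closure, no decarbonylation, intact acetates and an intact 5Z alkene: a six-membered ring formed by syn addition would hold a trans double bond and is therefore excluded, the three-atom tether with the quaternary C12 (gem-disubstituent effect) should make alkyne insertion faster than CO extrusion, and the mild catalyst at room temperature should leave the allylic and propargylic acetates alone. The skipped diene could only give six- or seven-membered ketones and should not compete.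

Step 18
Reactants: 23 methyl (4R,5Z,7E,12R,14Z,17Z)-4,12-diacetoxy-9-oxoprosta-5,7,14,17-tetraenoate
Product: 24 methyl (4R,5Z,7E,12S,14Z,17Z)-4,12-diacetoxy-9-[(trimethylsilyl)oxy]prosta-5,7,9,14,17-pentaenoate
Conditions: TMSOTf (1.3 equiv), Et3N (2 equiv), CH2Cl2, −78 → 0 °C; non-aqueous work-up, used at once
Reagents that add atoms: trimethylsilyl trifluoromethanesulfonate, C[Si](C)(C)OS(=O)(=O)C(F)(F)F
Why: Soft enolisation with a silyl triflate and an amine silylates the ketone much faster than the esters, and since C8 bears no hydrogen the enol ether can only form toward C10.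

Step 19
Reactants: 24 methyl (4R,5Z,7E,12S,14Z,17Z)-4,12-diacetoxy-9-[(trimethylsilyl)oxy]prosta-5,7,9,14,17-pentaenoate
Product: 25 17,18-dehydroclavulone I, methyl (4R,5Z,7E,12S,14Z,17Z)-4,12-diacetoxy-9-oxoprosta-5,7,10,14,17-pentaenoate
Conditions: Pd(OAc)2 (1.1 equiv), MeCN, rt
Reagents that add atoms: none
Why: In this Saegusa–Ito oxidation Pd(II) turns the silyl enol ether into the C10 palladium enolate and β-hydride elimination from C11 installs the C10=C11 enone, the phosphine-free medium keeping the palladium(0) formed from ionising the allylic acetate.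

**Compound list**

1 | methyl 4-chloro-4-oxobutanoate | COC(=O)CCC(Cl)=O | starting material
2 | ethynyltrimethylsilane | C[Si](C)(C)C#C | starting material
3 | methyl 4-oxo-6-(trimethylsilyl)hex-5-ynoate | COC(=O)CCC(=O)C#C[Si](C)(C)C | intermediate
4 | methyl (4R)-4-hydroxy-6-(trimethylsilyl)hex-5-ynoate | COC(=O)CC[C@@H](O)C#C[Si](C)(C)C | intermediate
5 | methyl (4R)-4-acetoxy-6-(trimethylsilyl)hex-5-ynoate | COC(=O)CC[C@@H](OC(C)=O)C#C[Si](C)(C)C | intermediate
6 | methyl (4R)-4-acetoxy-6-iodohex-5-ynoate | COC(=O)CC[C@@H](OC(C)=O)C#CI | intermediate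
7 | methyl (4R,5Z)-4-acetoxy-6-iodohex-5-enoate | COC(=O)CC[C@@H](OC(C)=O)/C=C\I | intermediate
8 | tert-butyldimethyl(prop-2-en-1-yloxy)silane | C=CCO[Si](C)(C)C(C)(C)C | starting material
9 | 2-bromoprop-2-en-1-ol | OCC(Br)=C | starting material
10 | 9-{3-[(tert-butyldimethylsilyl)oxy]propyl}-9-borabicyclo[3.3.1]nonane | CC(C)(C)[Si](C)(C)OCCCB1C2CCCC1CCC2 | intermediate
11 | 2-{3-[(tert-butyldimethylsilyl)oxy]propyl}prop-2-en-1-ol | C=C(CO)CCCO[Si](C)(C)C(C)(C)C | intermediate
12 | [(2S)-2-{3-[(tert-butyldimethylsilyl)oxy]propyl}oxiran-2-yl]methanol | OC[C@@]1(CCCO[Si](C)(C)C(C)(C)C)CO1 | intermediate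
13 | (2R)-2-{3-[(tert-butyldimethylsilyl)oxy]propyl}pent-4-yne-1,2-diol | OC[C@@](O)(CCCO[Si](C)(C)C(C)(C)C)CC#C | intermediate
14 | 1-bromopent-2-yne | CCC#CCBr | starting material
15 | (2R)-2-{3-[(tert-butyldimethylsilyl)oxy]propyl}deca-4,7-diyne-1,2-diol | OC[C@@](O)(CCCO[Si](C)(C)C(C)(C)C)CC#CCC#CCC | intermediate
16 | (2R,4Z,7Z)-2-{3-[(tert-butyldimethylsilyl)oxy]propyl}deca-4,7-diene-1,2-diol | OC[C@@](O)(CCCO[Si](C)(C)C(C)(C)C)C/C=C\C/C=C\CC | intermediate
17 | (2R,4Z,7Z)-2-{3-[(tert-butyldimethylsilyl)oxy]propyl}-2-hydroxydeca-4,7-dienal | O=C[C@@](O)(CCCO[Si](C)(C)C(C)(C)C)C/C=C\C/C=C\CC | intermediate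
18 | (4R,6Z,9Z)-1-[(tert-butyldimethylsilyl)oxy]-4-ethynyldodeca-6,9-dien-4-ol | C#C[C@@](O)(CCCO[Si](C)(C)C(C)(C)C)C/C=C\C/C=C\CC | intermediate
19 | methyl (4R,5Z,9R,11Z,14Z)-4-acetoxy-9-{3-[(tert-butyldimethylsilyl)oxy]propyl}-9-hydroxyheptadeca-5,11,14-trien-7-ynoate | CC/C=C\C/C=C\C[C@](O)(CCCO[Si](C)(C)C(C)(C)C)C#C/C=C\[C@@H](CCC(=O)OC)OC(C)=O | intermediate
20 | methyl (4R,5Z,9R,11Z,14Z)-4,9-diacetoxy-9-{3-[(tert-butyldimethylsilyl)oxy]propyl}heptadeca-5,11,14-trien-7-ynoate | CC/C=C\C/C=C\C[C@](OC(C)=O)(CCCO[Si](C)(C)C(C)(C)C)C#C/C=C\[C@@H](CCC(=O)OC)OC(C)=O | intermediate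
21 | methyl (4R,5Z,9R,11Z,14Z)-4,9-diacetoxy-9-(3-hydroxypropyl)heptadeca-5,11,14-trien-7-ynoate | CC/C=C\C/C=C\C[C@](OC(C)=O)(CCCO)C#C/C=C\[C@@H](CCC(=O)OC)OC(C)=O | intermediate
22 | methyl (4R,5Z,9R,11Z,14Z)-4,9-diacetoxy-9-(3-oxopropyl)heptadeca-5,11,14-trien-7-ynoate | CC/C=C\C/C=C\C[C@](OC(C)=O)(CCC=O)C#C/C=C\[C@@H](CCC(=O)OC)OC(C)=O | intermediate
23 | methyl (4R,5Z,7E,12R,14Z,17Z)-4,12-diacetoxy-9-oxoprosta-5,7,14,17-tetraenoate (10,11-dihydro-17,18-dehydroclavulone I) | CC/C=C\C/C=C\C[C@]1(OC(C)=O)CCC(=O)/C1=C/C=C\[C@@H](CCC(=O)OC)OC(C)=O | intermediate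
24 | methyl (4R,5Z,7E,12S,14Z,17Z)-4,12-diacetoxy-9-[(trimethylsilyl)oxy]prosta-5,7,9,14,17-pentaenoate | CC/C=C\C/C=C\C[C@]1(OC(C)=O)CC=C(O[Si](C)(C)C)/C1=C/C=C\[C@@H](CCC(=O)OC)OC(C)=O | intermediate
25 | 17,18-dehydroclavulone I, methyl (4R,5Z,7E,12S,14Z,17Z)-4,12-diacetoxy-9-oxoprosta-5,7,10,14,17-pentaenoate | CC/C=C\C/C=C\C[C@]1(OC(C)=O)C=CC(=O)/C1=C/C=C\[C@@H](CCC(=O)OC)OC(C)=O | target

**Count and risks**

Total step count: 19. Longest linear sequence: 14 steps (steps 6–19, from 8 to 25); the side chain 7 takes 5 steps (steps 1–5).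

Steps most likely to fail:

1. Step 17 (hydroacylation). What may go wrong: extrusion of CO from the acyl rhodium hydride before the alkyne inserts, ionisation or 1,3-acyloxy shift of the tertiary propargylic acetate at the cationic metal, and Z→E scrambling of the C5=C6 alkene through an η3-bound dienyl rhodium species. Fallback, setting out from aldehyde 22 and returning at ketone 23: the same C8–C9 bond is made at the alcohol oxidation level by nickel(0)-catalysed reductive cyclisation of the ynal with triethylsilane (Ni(cod)2, an N-heterocyclic carbene or PBu3, THF, rt). Oxidative cyclisation of aldehyde and alkyne to an oxanickelacycle, Si–H σ-bond metathesis and C–H reductive elimination place hydrogen on C7 cis to C9. This should give methyl (4R,5Z,7Z,12R,14Z,17Z)-4,12-diacetoxy-9-[(triethylsilyl)oxy]prosta-5,7,14,17-tetraenoate F1 as a mixture of C9 epimers; its 7Z descriptor is the same geometry as 7E in 23, only the CIP priority at C8 differs. HF·pyridine would free the allylic alcohol methyl (4R,5Z,7Z,12R,14Z,17Z)-4,12-diacetoxy-9-hydroxyprosta-5,7,14,17-tetraenoate F2, and MnO2 would oxidise it to 23.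

2. Step 19 (dehydrogenation). What may go wrong: palladium(0) released during the oxidation ionises the doubly allylic tertiary acetate of the product, with loss of acetate and decomposition through a cyclopentadienone, or protonation of the palladium enolate simply returns 23. Fallback, setting out from silyl enol ether 24 and returning at target 25: phenylselenenyl chloride (CH2Cl2, −78 °C) should give methyl (4R,5Z,7E,12S,14Z,17Z)-4,12-diacetoxy-9-oxo-10-(phenylselanyl)prosta-5,7,14,17-tetraenoate F3 (C10 epimers). H2O2/pyridine at 0 °C would oxidise it to the selenoxide methyl (4R,5Z,7E,12S,14Z,17Z)-4,12-diacetoxy-9-oxo-10-(phenylseleninyl)prosta-5,7,14,17-tetraenoate F4, which undergoes syn elimination toward C11 below room temperature and gives 25 without any low-valent metal.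

3. Step 8 (epoxide opening). What may go wrong: slow SN2 attack at the neopentyl-like CH2 next to the alkoxide-bearing quaternary carbon, base-induced loss or migration of the silyl group, and oligomerisation by alkoxide attack on a second epoxide. Fallback, setting out from epoxy alcohol 12 and returning at diene diol 16 (steps 9 and 10 are then not needed): the whole C14–C20 unit is brought in as a preformed (Z,Z)-alkenyl nucleophile. Commercial (Z)-hex-3-en-1-ol is oxidised with Dess–Martin periodinane to (Z)-hex-3-enal F5. A Stork–Zhao olefination (iodomethyltriphenylphosphonium iodide, NaHMDS, THF/HMPA, −78 °C) gives (1Z,4Z)-1-iodohepta-1,4-diene F6. Iodine–lithium exchange (t-BuLi, Et2O, −78 °C) gives (1Z,4Z)-hepta-1,4-dien-1-yllithium F7 with retention of geometry. An excess of F7 with BF3·OEt2 at −78 °C opens 12 at its CH2 terminus and gives 16.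

Further compounds
F1 | step 17 | methyl (4R,5Z,7Z,12R,14Z,17Z)-4,12-diacetoxy-9-[(triethylsilyl)oxy]prosta-5,7,14,17-tetraenoate (C9 epimers) | CC/C=C\C/C=C\C[C@]1(OC(C)=O)CCC(O[Si](CC)(CC)CC)/C1=C/C=C\[C@@H](CCC(=O)OC)OC(C)=O
F2 | step 17 | methyl (4R,5Z,7Z,12R,14Z,17Z)-4,12-diacetoxy-9-hydroxyprosta-5,7,14,17-tetraenoate (C9 epimers) | CC/C=C\C/C=C\C[C@]1(OC(C)=O)CCC(O)/C1=C/C=C\[C@@H](CCC(=O)OC)OC(C)=O
F3 | step 19 | methyl (4R,5Z,7E,12S,14Z,17Z)-4,12-diacetoxy-9-oxo-10-(phenylselanyl)prosta-5,7,14,17-tetraenoate (C10 epimers) | CC/C=C\C/C=C\C[C@]1(OC(C)=O)CC([Se]c2ccccc2)C(=O)/C1=C/C=C\[C@@H](CCC(=O)OC)OC(C)=O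
F4 | step 19 | methyl (4R,5Z,7E,12S,14Z,17Z)-4,12-diacetoxy-9-oxo-10-(phenylseleninyl)prosta-5,7,14,17-tetraenoate (C10 epimers) | CC/C=C\C/C=C\C[C@]1(OC(C)=O)CC([Se](=O)c2ccccc2)C(=O)/C1=C/C=C\[C@@H](CCC(=O)OC)OC(C)=O
F5 | step 8 | (Z)-hex-3-enal | CC/C=C\CC=O
F6 | step 8 | (1Z,4Z)-1-iodohepta-1,4-diene | CC/C=C\C/C=C\I
F7 | step 8 | (1Z,4Z)-hepta-1,4-dien-1-yllithium | CC/C=C\C/C=C\[Li]
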